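The constants were set for the occasion, and the outcome is calculated.

No target can form before an open intermediate and a second intermediate stand in the flask together, and neither of them is charged.

| flask | substrate | partner | temperature | time | remark |
|---|---|---|---|---|---|
| Tuesday's | 0.20 mM | 1.05 equiv (fed, over 20 s) | 35 °C | 25 s | all else is in the flask from the start; the feed brings no volume worth counting |
| Monday's | 0.20 mM | 1.05 equiv (fed, over 20 s) |  | 25 s | the addition at 5 °C, then warmed to 35 °C; the feed brings no volume worth counting |
| Sunday's | 0.20 mM | 1.05 equiv |  | 25 s | everything together at the start at 5 °C, warmed to 35 °C at 20 s |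
| Wednesday's | 0.20 mM | 1.05 equiv | 35 °C | 25 s | everything together at the start |

    target ⇌ isomer of the product (K1 = 0.42, k1 = 0.035 s⁻¹, Ea1 = 75.0 kJ mol⁻¹, ΔH1 = −15.0 kJ mol⁻¹)
    2 open intermediate → homo product (k2 = 130 M⁻¹ s⁻¹, Ea2 = 39.0 kJ mol⁻¹)
    substrate → open intermediate (k3 = 0.091 s⁻¹, Ea3 = 88.0 kJ mol⁻¹)
    substrate ⇌ dormant form (K4 = 1.1, k4 = 0.36 s⁻¹, Ea4 = 84.0 kJ mol⁻¹, ΔH4 = −48.0 kJ mol⁻¹)
    open intermediate + second intermediate → target (k5 = 220 M⁻¹ s⁻¹, Ea5 = 36.0 kJ mol⁻¹)
    partner → second intermediate (k6 = 0.067 s⁻¹, Ea6 = 79.0 kJ mol⁻¹)
    (constants at 35 °C)

- percentages count the substrate that a species holds: one homo product counts as two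
- where a step has two of a species, its rate is k times that concentration squared, and two are used at each turn
- the constants hold at 35 °C; other temperatures follow from the activation energies and enthalpies

- the flask that comes out highest in amount of target, in percent of the substrate charged, or "all alike" when all lie within 1.5 percentage points (Tuesday's / Monday's / Sunday's / Wednesday's / all alike)
- target at the end, in percent of the substrate charged, Tuesday's
- target at the end, in percent of the substrate charged, Monday's
- target at the end, in percent of the substrate charged, Sunday's
- target at the end, in percent of the substrate charged, Wednesday's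

Ines holds a branching view. An open intermediate can couple with the second intermediate or pair to homo product. With each partner concentration taken at the charged 0.20 mM, these exits run at 0.0440 s⁻¹ and 0.0520 s⁻¹, a selectivity factor of 0.846. In Wednesday's the half-lives of activation, 7.6 s for substrate and 10 s for partner, are shorter than the 25 s allowed. She therefore treats activation as finished and expects all flasks alike.

I hold a clock view and count turns, a turn count being rate constant times time, or elapsed time in time constants. The forward step to the dormant form has a half-life of 1.9 s, shorter than the 7.6 s of opening. So I let substrate and dormant form share by their equilibrium constant, and open intermediate appears at 0.0433 s⁻¹. Over 25 s at 35 °C this gives 1.08 turns for opening, 1.76 for partner, counted in equivalents, and 1.10 for coupling. These counts are not large, so Wednesday's is still in mid-course at the end.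

Monday's and Sunday's have less time. I assume no turns at 5 °C, given activation energies of 88.0 kJ mol⁻¹ and 79.0 kJ mol⁻¹, which leaves 5.00 s warm. The counts then are 0.217, 0.352 and 0.220, each below one. Both intermediates therefore climb on straight lines, and integrating the product of two lines brings a factor of one third. The product of the counts over 3 is 0.559 %. This is the turn product, the share of substrate in target while the counts stay below one.

For Wednesday's the opening count exceeds one, so the straight lines fail and I give no number. I commit to an order: Wednesday's first, then Tuesday's, whose feed of 20 s outlasts the partner half-life, and the cold-start flasks last, near 0.559 %.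

The forecast takes my side, naming Wednesday's with 14 %, then 8.4 % for Tuesday's, 0.7 % for Monday's and 0.8 % for Sunday's, because “target tracks how long open and second intermediates coexist”; its cold figures stand above my 0.559 %.

Wednesday's comes out highest at 14.7 %, with Tuesday's at 8.47 %, Monday's at 0.672 % and Sunday's at 0.740 %. Ines's region lies later and holds for 3 of the flasks: at 250 s, Wednesday's reads 47.2 %, Monday's 47.0 % and Sunday's 47.1 %, but Tuesday's stands lower at 43.5 %. Monday's stands above the turn product of 0.559 %. The turn product is proportional to the partner count, so cutting Monday's partner to 0.630 equiv should scale its target to 0.403 %, and that neighbouring flask reads 0.406 %.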